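## The problem

Eritrichin 17 is a depside: a 4-aryl-2-naphthoic acid whose C2 carboxyl group is esterified with the secondary hydroxyl of (R)-3-(3,4-dihydroxyphenyl)lactic acid, (R)-danshensu 14. The naphthalene (ring A = C4a, C5–C8, C8a; ring B = C1–C4, C4a, C8a) carries a catechol on C6/C7, a 3,4-dihydroxyphenyl ring on C4 and hydrogen on C1, C3, C5 and C8. The aromatic half therefore poses a regiochemical task only: a 1,3-relation of aryl and carboxyl on ring B and a vicinal dioxygen pattern on ring A. The single stereocentre is the carbinol carbon of the lactate; it has nothing to control and nothing controls it, so it is best taken from the chiral pool and kept away from every step that could epimerise it. That carbon is α to a carboxyl group and carries an acyloxy group, so it is base-sensitive, and the ester joining the two halves is the bond most exposed to hydroxide and strong Lewis acids. The three catechols oxidise readily in basic, aerobic media and must stay masked to the end; because the target has no alkene, hydrogenolysis is available as a neutral final unmasking. The feature that opens the route is ring A itself: C5(H)–C6(O)–C7(O)–C8(H) is the carbon chain of a 2,3-dioxygenated buta-1,3-diene, and the C4a–C8a bond to which it is fused is an edge of a benzoate ring, the formal triple bond of an aryne.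

## Retrosynthesis

**17 from 16.** Seven O–benzyl bonds are cut, six ethers and one ester. Hydrogenolysis is chosen over any acidic or basic unmasking because it leaves the depside ester and the α-stereocentre alone and the target offers nothing else to reduce. The forward reaction only has to run to completion.

**16 from 13 and 15.** The acyl C–O bond of the depside is cut. Acylating the hydroxyl of 15 does not touch any bond at the stereocentre, so the (R) configuration of 14 is carried over unchanged; 15 comes from 14 in one benzylation. This splits the target into an achiral naphthoic acid and a chiral-pool alcohol of about equal size. The forward step must activate the acid mildly enough not to epimerise the α-acyloxy ester it creates.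

**13 from 10 by way of 12 and 11.** No skeletal bond is cut; four O-methyl groups are exchanged for benzyl and the ester is saponified. Ring A necessarily arrives as a bis(methyl ether), since 6 is the available 2,3-dioxygenated diene. Aryl methyl ethers can only be removed with a boron trihalide or a comparably harsh reagent, which should never meet the depside ester. The demethylation is therefore placed at 10, an achiral naphthoate with no fragile group, and the two extra steps buy a neutral final deprotection.

**10 from 9.** Two hydrogens at C5 and C8 are removed; no skeletal bond changes. The 5,8-dihydronaphthalene is one oxidation level below the arene, and the gain in aromaticity makes the dehydrogenation easy.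

**9 from aryne 8 and diene 6.** The C4a–C5 and C8–C8a bonds are cut, which removes all of ring A together with both of its oxygens. The neighbouring cuts through ring B (benzannulation of a veratrole) must establish the aryl/carboxyl pattern during the ring closure. Here that pattern is already fixed on a simple benzene and the ring-forming partner is symmetric, so no regiochemical question arises. Aryne 8 comes from arylmagnesium species 7, and 7 from the ortho-iodoaryl triflate 5 by iodine–magnesium exchange. The forward step needs aryne generation that tolerates a methyl ester and a [4+2] addition that outruns [2+2] and ene pathways.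

**5 from 4, 3, 1 and 2.** The O–S bond of the triflate, the C5–I bond and the biaryl bond are cut in turn. The phenol of 1 serves three purposes: it tolerates the cross-coupling with 2, directs iodine to its one free ortho position in 3, and becomes the leaving group in 5. All carbon of the aryne precursor comes from two commercial arenes.

## Roads not taken

Alternative 1: The cut runs through C2–C3 and C4–C4a of ring B. In the forward direction two molecules of methyl 5-bromoferulate A1 are oxidised by FeCl3·6H2O or at an anode and couple at their side-chain carbons, which forms the future C2–C3 bond. One arene then closes onto the benzylic carbon of the other half (C4–C4a) to give the racemic trans 1-aryl-1,2-dihydronaphthalene-2,3-diester A2.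
- Merits: the whole C18 skeleton, ring B and four of the six phenolic oxygens arise in one step from the cheap C9 cinnamate A1, with no organometallic reagent and no cryogenic step. In bond economy this is the better road.
- Weak points: A2 has a second carboxyl group on the carbon that becomes C3, where eritrichin has hydrogen. The two esters would have to be told apart and one removed. The two bromine blocking groups would have to be taken off, the ring dehydrogenated (destroying both new stereocentres) and the guaiacol methyl ethers cleaved, all before 14 can be attached. Oxidative phenol couplings of this kind also give mixtures of linkage isomers.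
- Comparison: the chosen plan spends three steps on the aryne precursor 5 but then delivers exactly the required pattern, one carboxyl and hydrogen at C3, with nothing to delete.

Alternative 2: The cut removes the O–Cα and Cα–C(=O) bonds of the lactate unit. Acid 13, [3,4-bis(benzyloxy)phenyl]acetaldehyde A3 and tert-octyl isocyanide A4 would combine in a Passerini reaction under a chiral phosphoric acid to give the (R)-α-acyloxy amide A5.
- Merits: the stereocentre is set by a catalyst, either enantiomer is accessible, and the route does not depend on a supply of 14. If 14 of the right configuration were not available, this would be the better way to make the centre.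
- Weak points: A3 is an enolisable arylacetaldehyde that self-condenses easily, and such aldehydes are the poorest substrates for enantioselective Passerini chemistry. A5 ends in a hindered secondary amide, which must be converted into a free acid without cleaving the more labile naphthoate ester next to it or epimerising the centre.
- Comparison: this road says nothing about the naphthalene, since acid 13 must be made anyway. It is an alternative only to step 10 of the chosen plan, which obtains the same centre with full configurational certainty from the chiral pool in a single acylation.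

Alternative 3: The cut runs through C1–C2 and C3–C4 of ring B. Irradiation of the 2-benzylbenzaldehyde A6 gives the hydroxy-ortho-quinodimethane A7 by photoenolisation. A7 adds the propiolate ester A8 of protected 14, and acid-induced loss of water then aromatises ring B and gives A9, which is identical with 16.
- Merits: it is the most convergent road. Ring B forms with the depside already in place, A9 is one hydrogenolysis from 17, and no protecting-group exchange is needed. In step count after ring formation it beats the chosen plan.
- Weak points: A6 is a tetra-oxygenated diarylmethane aldehyde that needs its own multistep synthesis. The regiochemistry with the unsymmetrical alkyne A8 depends on the hydroxyl terminus of A7 dominating its aryl terminus. Alkynes are sluggish partners for photoenols. The chiral fragment, as the electrophilic propiolate A8, is exposed to light and then acid at the most demanding step.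
- Comparison: the chosen plan uses a thermal ring construction with a symmetric diene, so regiochemistry cannot go wrong. It uses only commercial building blocks and introduces the stereocentre after all harsh operations are over.

Key step: step 4

Remark on the chemistry: (R)-danshensu 14 is taken as the free acid; its commercial sodium salt would be used in step 9 in the same way with one equivalent less of K2CO3.

## Route

Step 1
Reactants: 1 methyl 3-bromo-4-hydroxybenzoate; 2 3,4-dimethoxyphenylboronic acid
Product: 3 methyl 3-(3,4-dimethoxyphenyl)-4-hydroxybenzoate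
Conditions: Pd(PPh3)4 (3 mol %), K2CO3 (3 equiv), 1,4-dioxane/H2O 4:1, 85 °C
Reagents that add atoms: none
Why: Suzuki–Miyaura cross-coupling of an aryl bromide; the phenol is carried as its phenoxide, and aqueous carbonate at this temperature should not saponify the electron-rich benzoate.

Step 2
Reactants: 3 methyl 3-(3,4-dimethoxyphenyl)-4-hydroxybenzoate
Product: 4 methyl 3-(3,4-dimethoxyphenyl)-4-hydroxy-5-iodobenzoate
Conditions: NaI (1.1 equiv), NaOH (1.0 equiv), aq. NaOCl (1.1 equiv, slow addition), MeOH, 0 °C; aq. Na2S2O3, then 1 M HCl
Reagents that add atoms: sodium iodide, [Na+].[I-]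
Why: Electrophilic aromatic iodination of the phenoxide by the hypoiodite formed in the flask from iodide and hypochlorite; only one ortho position is free (the other carries the aryl group, the para position the ester), and in base the phenoxide should react far faster than the non-phenolic veratryl ring.

Step 3
Reactants: 4 methyl 3-(3,4-dimethoxyphenyl)-4-hydroxy-5-iodobenzoate
Product: 5 methyl 3-(3,4-dimethoxyphenyl)-5-iodo-4-(trifluoromethanesulfonyloxy)benzoate
Conditions: Tf2O (1.3 equiv), pyridine (3 equiv), CH2Cl2, 0 °C → rt
Reagents that add atoms: trifluoromethanesulfonic anhydride, O=S(=O)(OS(=O)(=O)C(F)(F)F)C(F)(F)F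
Why: O-Sulfonylation of a phenol with triflic anhydride and pyridine; this reagent pair also converts di-ortho-substituted phenols, and nothing else in 4 is nucleophilic.

Step 4
Reactants: 5 methyl 3-(3,4-dimethoxyphenyl)-5-iodo-4-(trifluoromethanesulfonyloxy)benzoate; 6 2,3-dimethoxybuta-1,3-diene
Product: 9 methyl 4-(3,4-dimethoxyphenyl)-6,7-dimethoxy-5,8-dihydronaphthalene-2-carboxylate, via arylmagnesium chloride 7 (not isolated), via aryne 8 (not isolated)
Conditions: 6 (5 equiv), Me3SiCH2MgCl (1.5 equiv, added last), THF, −78 °C; sat. aq. NaHCO3; chromatography on Et3N-treated SiO2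
Reagents that add atoms: none
Why: Iodine–magnesium exchange at the electron-poor C–I bond of 5 with the non-nucleophilic silylmethyl Grignard reagent should give arylmagnesium chloride 7 at −78 °C without attack on the methyl ester, and 7 loses magnesium chloride triflate by 1,2-elimination to give aryne 8. Aryne 8 is trapped by the s-cis conformer of diene 6 in a concerted suprafacial [4+2] cycloaddition (aryne Diels–Alder reaction) that forms C4a–C5 and C8–C8a together. Ring A is thus closed as a six-membered carbocycle by intermolecular cycloaddition, both ring bonds arising in the same event and the C6–C7 bis(enol ether) double bond being left behind. The closest known reaction type is the Diels–Alder trapping of arynes from ortho-iodoaryl triflates by acyclic 2,3-disubstituted buta-1,3-dienes. No stereocentre is formed. Regioselectivity is not needed, because 6 has a twofold axis and both orientations on the unsymmetrical aryne give the same adduct. The step needs periselectivity ([4+2] over [2+2] addition to one enol ether and over an ene reaction) and chemoselectivity (diene over Grignard reagent as aryne trap); the first is secured by the absence of allylic hydrogen in 6 and the poor 4π reactivity of the veratryl ring, the second by the excess of 6 present before the Grignard reagent is added. The acid-labile adduct is isolated on triethylamine-treated silica.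

Step 5
Reactants: 9 methyl 4-(3,4-dimethoxyphenyl)-6,7-dimethoxy-5,8-dihydronaphthalene-2-carboxylate
Product: 10 methyl 4-(3,4-dimethoxyphenyl)-6,7-dimethoxy-2-naphthoate
Conditions: DDQ (1.1 equiv), NaHCO3 (solid, 3 equiv), PhMe, 0 °C → rt
Reagents that add atoms: none
Why: Quinone dehydrogenation of a 1,4-dihydroarene: hydride abstraction from a methylene that is both benzylic and allylic to an enol ether, then proton loss, driven by formation of the naphthalene. The bicarbonate buffers the acidic hydroquinone so that the enol ethers are oxidised before they can hydrolyse.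

Step 6
Reactants: 10 methyl 4-(3,4-dimethoxyphenyl)-6,7-dimethoxy-2-naphthoate
Product: 11 methyl 4-(3,4-dihydroxyphenyl)-6,7-dihydroxy-2-naphthoate
Conditions: BBr3 (8 equiv, 1 M in CH2Cl2), CH2Cl2, −78 → 0 °C; MeOH quench at 0 °C, co-evaporation with MeOH
Reagents that add atoms: none
Why: Lewis-acid cleavage of aryl methyl ethers with BBr3 (bromide attack on the O-methyl group of the boron-complexed ether); an aryl carboxylic methyl ester reacts much more slowly at or below 0 °C, and 10 has no stereocentre or other fragile group.

Step 7
Reactants: 11 methyl 4-(3,4-dihydroxyphenyl)-6,7-dihydroxy-2-naphthoate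
Product: 12 methyl 4-[3,4-bis(benzyloxy)phenyl]-6,7-bis(benzyloxy)-2-naphthoate
Conditions: BnBr (4.8 equiv), K2CO3 (6 equiv), DMF, argon, rt → 50 °C
Reagents that add atoms: benzyl bromide, BrCc1ccccc1
Why: Williamson ether synthesis on four phenoxides; carbonate in DMF leaves the methyl ester intact, and exclusion of air prevents oxidation of the catecholates.

Step 8
Reactants: 12 methyl 4-[3,4-bis(benzyloxy)phenyl]-6,7-bis(benzyloxy)-2-naphthoate
Product: 13 4-[3,4-bis(benzyloxy)phenyl]-6,7-bis(benzyloxy)-2-naphthoic acid
Conditions: LiOH·H2O (5 equiv), THF/MeOH/H2O 3:1:1, 50 °C; 1 M HCl to pH 2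
Reagents that add atoms: lithium hydroxide, [Li+].[OH-]
Why: Ester saponification by acyl–oxygen cleavage; benzyl ethers are inert to hydroxide and the molecule has no stereocentre.

Step 9
Reactants: 14 (R)-danshensu, (R)-3-(3,4-dihydroxyphenyl)-2-hydroxypropanoic acid
Product: 15 benzyl (R)-3-[3,4-bis(benzyloxy)phenyl]-2-hydroxypropanoate
Conditions: BnBr (3.3 equiv), K2CO3 (3.5 equiv), DMF, argon, rt
Reagents that add atoms: benzyl bromide, BrCc1ccccc1
Why: Carbonate-mediated O-alkylation of the carboxylate and the two phenoxides; the secondary alcohol is not deprotonated by carbonate and stays free, and the α-C–H of a hydroxy ester is not acidic enough to epimerise, so the (R) centre is carried through.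

Step 10
Reactants: 13 4-[3,4-bis(benzyloxy)phenyl]-6,7-bis(benzyloxy)-2-naphthoic acid; 15 benzyl (R)-3-[3,4-bis(benzyloxy)phenyl]-2-hydroxypropanoate
Product: 16 (R)-1-(benzyloxy)-3-[3,4-bis(benzyloxy)phenyl]-1-oxopropan-2-yl 4-[3,4-bis(benzyloxy)phenyl]-6,7-bis(benzyloxy)-2-naphthoate
Conditions: EDC·HCl (1.5 equiv), DMAP (0.2 equiv), CH2Cl2, 0 °C → rt
Reagents that add atoms: none
Why: Steglich esterification (carbodiimide activation, acyl transfer by DMAP); the alcohol oxygen is acylated and no bond at the stereocentre is broken, so (R) is retained. Sub-stoichiometric DMAP and low temperature limit epimerisation of the α-acyloxy ester formed.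

Step 11
Reactants: 16 (R)-1-(benzyloxy)-3-[3,4-bis(benzyloxy)phenyl]-1-oxopropan-2-yl 4-[3,4-bis(benzyloxy)phenyl]-6,7-bis(benzyloxy)-2-naphthoate
Product: 17 eritrichin, (R)-3-(3,4-dihydroxyphenyl)-2-{[4-(3,4-dihydroxyphenyl)-6,7-dihydroxy-2-naphthoyl]oxy}propanoic acid
Conditions: H2 (1 atm), 10% Pd/C, THF/MeOH 1:1, rt
Reagents that add atoms: none
Why: Heterogeneous hydrogenolysis of six benzyl ethers and one benzyl ester; the substrate has no alkene, the naphthalene and the depside ester are inert under these neutral conditions, and the stereocentre is not touched.

## Compound list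

1 | methyl 3-bromo-4-hydroxybenzoate | COC(=O)c1ccc(O)c(Br)c1 | starting material
2 | 3,4-dimethoxyphenylboronic acid | COc1ccc(B(O)O)cc1OC | starting material
3 | methyl 3-(3,4-dimethoxyphenyl)-4-hydroxybenzoate | COC(=O)c1ccc(O)c(-c2ccc(OC)c(OC)c2)c1 | intermediate
4 | methyl 3-(3,4-dimethoxyphenyl)-4-hydroxy-5-iodobenzoate | COC(=O)c1cc(I)c(O)c(-c2ccc(OC)c(OC)c2)c1 | intermediate
5 | methyl 3-(3,4-dimethoxyphenyl)-5-iodo-4-(trifluoromethanesulfonyloxy)benzoate | COC(=O)c1cc(I)c(OS(=O)(=O)C(F)(F)F)c(-c2ccc(OC)c(OC)c2)c1 | intermediate
6 | 2,3-dimethoxybuta-1,3-diene | C=C(OC)C(OC)=C | starting material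
7 | methyl 3-(chloromagnesio)-5-(3,4-dimethoxyphenyl)-4-(trifluoromethanesulfonyloxy)benzoate | COC(=O)c1cc([Mg]Cl)c(OS(=O)(=O)C(F)(F)F)c(-c2ccc(OC)c(OC)c2)c1 | intermediate (not isolated)
8 | methyl 3-(3,4-dimethoxyphenyl)-4,5-didehydrobenzoate (aryne) | COC(=O)C1=CC#CC(c2ccc(OC)c(OC)c2)=C1 | intermediate (not isolated)
9 | methyl 4-(3,4-dimethoxyphenyl)-6,7-dimethoxy-5,8-dihydronaphthalene-2-carboxylate | COC(=O)c1cc2c(c(-c3ccc(OC)c(OC)c3)c1)CC(OC)=C(OC)C2 | intermediate
10 | methyl 4-(3,4-dimethoxyphenyl)-6,7-dimethoxy-2-naphthoate | COC(=O)c1cc(-c2ccc(OC)c(OC)c2)c2cc(OC)c(OC)cc2c1 | intermediate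
11 | methyl 4-(3,4-dihydroxyphenyl)-6,7-dihydroxy-2-naphthoate | COC(=O)c1cc(-c2ccc(O)c(O)c2)c2cc(O)c(O)cc2c1 | intermediate
12 | methyl 4-[3,4-bis(benzyloxy)phenyl]-6,7-bis(benzyloxy)-2-naphthoate | COC(=O)c1cc(-c2ccc(OCc3ccccc3)c(OCc3ccccc3)c2)c2cc(OCc3ccccc3)c(OCc3ccccc3)cc2c1 | intermediate
13 | 4-[3,4-bis(benzyloxy)phenyl]-6,7-bis(benzyloxy)-2-naphthoic acid | OC(=O)c1cc(-c2ccc(OCc3ccccc3)c(OCc3ccccc3)c2)c2cc(OCc3ccccc3)c(OCc3ccccc3)cc2c1 | intermediate
14 | (R)-danshensu, (R)-3-(3,4-dihydroxyphenyl)-2-hydroxypropanoic acid | O[C@H](Cc1ccc(O)c(O)c1)C(=O)O | starting material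
15 | benzyl (R)-3-[3,4-bis(benzyloxy)phenyl]-2-hydroxypropanoate | O[C@H](Cc1ccc(OCc2ccccc2)c(OCc2ccccc2)c1)C(=O)OCc1ccccc1 | intermediate
16 | (R)-1-(benzyloxy)-3-[3,4-bis(benzyloxy)phenyl]-1-oxopropan-2-yl 4-[3,4-bis(benzyloxy)phenyl]-6,7-bis(benzyloxy)-2-naphthoate | O=C(O[C@H](Cc1ccc(OCc2ccccc2)c(OCc2ccccc2)c1)C(=O)OCc1ccccc1)c1cc(-c2ccc(OCc3ccccc3)c(OCc3ccccc3)c2)c2cc(OCc3ccccc3)c(OCc3ccccc3)cc2c1 | intermediate
17 | eritrichin | O=C(O[C@H](Cc1ccc(O)c(O)c1)C(=O)O)c1cc(-c2ccc(O)c(O)c2)c2cc(O)c(O)cc2c1 | target

## Step count and least certain steps

Total: 11 steps. Longest linear sequence: 10 steps (steps 1–8, 10 and 11); step 9 is a one-step side branch.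

**Step 4 (key step).** The aryne may be diverted before it meets the s-cis diene. The likely diversions are [2+2] addition to a single enol ether double bond, capture by the Grignard reagent or by magnesium halide, and oligomerisation. The cause is that a 2,3-disubstituted diene populates its s-cis form only partly, while enol ethers are competent two-π partners for arynes. The adduct may in addition lose its enol ethers by hydrolysis during isolation. The fallback abandons the aryne and builds ring B onto a preformed dimethoxybenzene ring by known chemistry; it would be used only if this disconnection cannot be saved. Stobbe condensation of commercial 3,4-dimethoxybenzaldehyde with dimethyl succinate (NaOMe, MeOH, reflux) should give (E)-4-(3,4-dimethoxyphenyl)-3-(methoxycarbonyl)but-3-enoic acid F1. Heating F1 in Ac2O with NaOAc should cyclise it, para to a methoxy group, to methyl 4-acetoxy-6,7-dimethoxy-2-naphthoate F2. K2CO3 in MeOH should free methyl 4-hydroxy-6,7-dimethoxy-2-naphthoate F3, and Tf2O with pyridine should convert it into methyl 6,7-dimethoxy-4-(trifluoromethanesulfonyloxy)-2-naphthoate F4. Suzuki–Miyaura coupling of F4 with boronic acid 2 (Pd(PPh3)4, K2CO3, dioxane/H2O) should give 10. The fallback sets out from 2 and returns to the route at 10.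

**Step 10.** Acylation of the hindered, electron-poor secondary hydroxyl may be slow. The carbodiimide-activated acid would then rearrange to an unreactive N-acylurea, and prolonged contact with DMAP could epimerise the α-acyloxy ester once formed. The fallback makes the C–O bond by displacement at the stereocentre with double inversion. Appel bromination of 15 (CBr4, PPh3, CH2Cl2, 0 °C) should give, with inversion, benzyl (S)-2-bromo-3-[3,4-bis(benzyloxy)phenyl]propanoate F5. The caesium salt of 13 (Cs2CO3, DMF, 0 °C → rt) should displace bromide with a second inversion and give 16 with the (R) configuration. The fallback sets out from 15 and 13 and returns at 16.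

**Step 2.** Chemoselectivity may be lost, either by iodination of the veratryl ring para to a methoxy group or by hypochlorite oxidation of the electron-rich biaryl phenol, because 3 contains two activated arenes. The fallback brings the iodine in before the veratryl ring exists. Commercial methyl 4-hydroxy-3,5-diiodobenzoate, used in excess and recovered, would be coupled once with boronic acid 2 (Pd(PPh3)4, K2CO3, dioxane/H2O) to give 4 directly. The fallback sets out from 2 and returns at 4; it makes no new compound, and its entry below is F0.

**Step 6.** Ether cleavage may stop short of four demethylations, the methyl ester may be partly lost, and the free tetraphenol may oxidise in air during isolation. The fallback gives up retention of the ester and cleaves every O-methyl bond at once. Heating 10 in molten pyridinium chloride (neat, 190 °C, argon) should cleave the four aryl methyl ethers and the methyl ester by chloride attack at methyl and give 4-(3,4-dihydroxyphenyl)-6,7-dihydroxy-2-naphthoic acid F6. Without purification, BnBr and K2CO3 in DMF should convert F6 into benzyl 4-[3,4-bis(benzyloxy)phenyl]-6,7-bis(benzyloxy)-2-naphthoate F7, and saponification of F7 with LiOH should give 13. The fallback sets out from 10 and returns at 13.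

## Further compounds

F1 | step 4 | (E)-4-(3,4-dimethoxyphenyl)-3-(methoxycarbonyl)but-3-enoic acid | COC(=O)/C(CC(=O)O)=C/c1ccc(OC)c(OC)c1
F2 | step 4 | methyl 4-acetoxy-6,7-dimethoxy-2-naphthoate | COC(=O)c1cc(OC(C)=O)c2cc(OC)c(OC)cc2c1
F3 | step 4 | methyl 4-hydroxy-6,7-dimethoxy-2-naphthoate | COC(=O)c1cc(O)c2cc(OC)c(OC)cc2c1
F4 | step 4 | methyl 6,7-dimethoxy-4-(trifluoromethanesulfonyloxy)-2-naphthoate | COC(=O)c1cc(OS(=O)(=O)C(F)(F)F)c2cc(OC)c(OC)cc2c1
F5 | step 10 | benzyl (S)-2-bromo-3-[3,4-bis(benzyloxy)phenyl]propanoate | Br[C@@H](Cc1ccc(OCc2ccccc2)c(OCc2ccccc2)c1)C(=O)OCc1ccccc1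
F0 | step 2 | none | none
F6 | step 6 | 4-(3,4-dihydroxyphenyl)-6,7-dihydroxy-2-naphthoic acid | OC(=O)c1cc(-c2ccc(O)c(O)c2)c2cc(O)c(O)cc2c1
F7 | step 6 | benzyl 4-[3,4-bis(benzyloxy)phenyl]-6,7-bis(benzyloxy)-2-naphthoate | O=C(OCc1ccccc1)c1cc(-c2ccc(OCc3ccccc3)c(OCc3ccccc3)c2)c2cc(OCc3ccccc3)c(OCc3ccccc3)cc2c1
A1 | alternative 1 | methyl 5-bromoferulate | COC(=O)/C=C/c1cc(OC)c(O)c(Br)c1
A2 | alternative 1 | racemic trans dimethyl 8-bromo-1-(3-bromo-4-hydroxy-5-methoxyphenyl)-7-hydroxy-6-methoxy-1,2-dihydronaphthalene-2,3-dicarboxylate (one enantiomer drawn) | COC(=O)C1=Cc2cc(OC)c(O)c(Br)c2[C@@H](c2cc(Br)c(O)c(OC)c2)[C@@H]1C(=O)OC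
A3 | alternative 2 | [3,4-bis(benzyloxy)phenyl]acetaldehyde | O=CCc1ccc(OCc2ccccc2)c(OCc2ccccc2)c1
A4 | alternative 2 | tert-octyl isocyanide (2-isocyano-2,4,4-trimethylpentane) | [C-]#[N+]C(C)(C)CC(C)(C)C
A5 | alternative 2 | (R)-3-[3,4-bis(benzyloxy)phenyl]-1-oxo-1-[(2,4,4-trimethylpentan-2-yl)amino]propan-2-yl 4-[3,4-bis(benzyloxy)phenyl]-6,7-bis(benzyloxy)-2-naphthoate | O=C(O[C@H](Cc1ccc(OCc2ccccc2)c(OCc2ccccc2)c1)C(=O)NC(C)(C)CC(C)(C)C)c1cc(-c2ccc(OCc3ccccc3)c(OCc3ccccc3)c2)c2cc(OCc3ccccc3)c(OCc3ccccc3)cc2c1
A6 | alternative 3 | 4,5-bis(benzyloxy)-2-[3,4-bis(benzyloxy)benzyl]benzaldehyde | O=Cc1cc(OCc2ccccc2)c(OCc2ccccc2)cc1Cc1ccc(OCc2ccccc2)c(OCc2ccccc2)c1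
A7 | alternative 3 | photoenol of A6, (E)-{3,4-bis(benzyloxy)-6-[(E)-3,4-bis(benzyloxy)benzylidene]cyclohexa-2,4-dien-1-ylidene}methanol | O/C=C1\C=C(OCc2ccccc2)C(OCc2ccccc2)=C/C1=C\c1ccc(OCc2ccccc2)c(OCc2ccccc2)c1
A8 | alternative 3 | benzyl (R)-3-[3,4-bis(benzyloxy)phenyl]-2-(propioloyloxy)propanoate | C#CC(=O)O[C@H](Cc1ccc(OCc2ccccc2)c(OCc2ccccc2)c1)C(=O)OCc1ccccc1
A9 | alternative 3 | eritrichin hexabenzyl ether benzyl ester (identical with 16) | O=C(O[C@H](Cc1ccc(OCc2ccccc2)c(OCc2ccccc2)c1)C(=O)OCc1ccccc1)c1cc(-c2ccc(OCc3ccccc3)c(OCc3ccccc3)c2)c2cc(OCc3ccccc3)c(OCc3ccccc3)cc2c1
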